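**Retrosynthetic overview**

1. Thiocladospolide F is a C2-symmetric sulfide of two identical 12-membered 5-hydroxy-4-oxo lactones. The usual cut (sulfide plus two macrocyclic 4-oxo-2-enolides by thia-Michael addition) is not used.
2. Key disconnection: both C2–S bonds by a stereospecific double SN2 of Na2S on a (2R)-α-triflyloxy lactone (two inversions give 2S,2'S). C4 is carried as a dioxolane so that no enone can form by E1cB and C2 is set by the substitution alone.
3. Monomer: the 12-membered ring is closed by ring-closing metathesis at C7=C8 and then hydrogenated. The C2–C3 bond and the 2R carbinol come from a catalytic enantioselective Mukaiyama aldol of a methyl-ketone enolsilane with a glyoxylate ester.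
4. Stereocentres: C11 from (R)-hex-5-en-2-ol, C5 from L-allylglycine (retentive diazotisation), C2 from the aldol catalyst and then inverted by sulfur.
5. Ring order: each lactone ring is closed first (identical rings, same batch). The sulfur bridge then joins two finished rings, and one acid step frees both ketones and both C5 alcohols.

Assumption (numbering): positions follow the seco acid, C1 = lactone carbonyl, C2 = sulfur-bearing carbon, C4 = ketone, C5 = carbinol, C11 = methyl-bearing carbinol.
Assumption (catalyst sense): (S,S)-Ph-pybox is taken as the ligand antipode that gives the 2R aldol; if the first run shows 2S, the (R,R)-ligand is used and nothing else changes.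

**Route**

Step 1
Reactants: 1 L-allylglycine, (S)-2-aminopent-4-enoic acid
Product: 2 (S)-2-hydroxypent-4-enoic acid
Conditions: NaNO2, 1 M H2SO4, H2O, 0 °C to rt
Reagents that add atoms: water, O
Why: Diazotisation of an α-amino acid, in which the carboxylate expels N2 to give an α-lactone that water opens, so the net substitution occurs with retention and fixes the future C5 as S.

Step 2
Reactants: 2 (S)-2-hydroxypent-4-enoic acid
Product: 3 (S)-2-hydroxy-N-methoxy-N-methylpent-4-enamide
Conditions: MeNHOMe·HCl, EDC·HCl, HOBt (cat.), N-methylmorpholine, CH2Cl2, 0 °C to rt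
Reagents that add atoms: N,O-dimethylhydroxylamine hydrochloride, CNOC.Cl
Why: Carbodiimide amide coupling gives the Weinreb amide needed for a clean single addition of a methyl nucleophile, and the stereocentre is not touched.

Step 3
Reactants: 3 (S)-2-hydroxy-N-methoxy-N-methylpent-4-enamide
Product: 4 (S)-2-(tert-butyldimethylsilyloxy)-N-methoxy-N-methylpent-4-enamide
Conditions: tBuMe2SiCl, imidazole, DMF, rt
Reagents that add atoms: tert-butyldimethylsilyl chloride, CC(C)(C)[Si](C)(C)Cl
Why: Standard silyl ether formation protects the future C5 hydroxyl with a group that survives base, Lewis acid, metathesis and hydrogenation and falls off in the final acid step.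

Step 4
Reactants: 4 (S)-2-(tert-butyldimethylsilyloxy)-N-methoxy-N-methylpent-4-enamide
Product: 5 (S)-3-(tert-butyldimethylsilyloxy)hex-5-en-2-one
Conditions: MeMgBr, THF, 0 °C; aq. NH4Cl
Reagents that add atoms: methylmagnesium bromide, C[Mg]Br
Why: Weinreb ketone synthesis, in which the chelated tetrahedral adduct blocks over-addition and the α-silyloxy centre is not epimerised.

Step 5
Reactants: 5 (S)-3-(tert-butyldimethylsilyloxy)hex-5-en-2-one
Product: 7 (S)-3-(tert-butyldimethylsilyloxy)-2-(trimethylsilyloxy)hexa-1,5-diene, via lithium enolate 6 (not isolated)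
Conditions: LiN(iPr)2 (commercial solution), THF, −78 °C; then Me3SiCl, −78 °C to 0 °C; pentane/NaHCO3 work-up, used crude
Reagents that add atoms: chlorotrimethylsilane, C[Si](C)(C)Cl
Why: Kinetic deprotonation takes the unhindered methyl proton rather than the hindered α-silyloxy methine, and O-silylation traps the terminal enolate as the enolsilane without touching C5.

Step 6
Reactants: 8 (R)-hex-5-en-2-ol (2 equiv); 9 L-(+)-tartaric acid
Product: 10 bis[(R)-hex-5-en-2-yl] (2R,3R)-tartrate
Conditions: TsOH·H2O (cat.), toluene, reflux, Dean–Stark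
Reagents that add atoms: none
Why: Fischer esterification with azeotropic water removal loads the chiral alcohol onto both carboxyls so that glycol cleavage returns two glyoxylate esters per diester.

Step 7
Reactants: 10 bis[(R)-hex-5-en-2-yl] (2R,3R)-tartrate
Product: 11 (R)-hex-5-en-2-yl glyoxylate
Conditions: H5IO6, Et2O, 0 °C to rt; dried azeotropically (toluene) before use
Reagents that add atoms: none
Why: Malaprade glycol cleavage gives the glyoxylate ester directly, and the terminal alkene is inert to periodic acid.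

Step 8
Reactants: 7 (S)-3-(tert-butyldimethylsilyloxy)-2-(trimethylsilyloxy)hexa-1,5-diene; 11 (R)-hex-5-en-2-yl glyoxylate
Product: 13 (R)-hex-5-en-2-yl (2R,5S)-5-(tert-butyldimethylsilyloxy)-2-hydroxy-4-oxooct-7-enoate, via aldol trimethylsilyl ether 12 (not isolated)
Conditions: ScCl3(THF)3/(S,S)-Ph-pybox/AgSbF6 (10 mol%), CH2Cl2, −78 °C; then 1 M HCl/THF, 0 °C
Reagents that add atoms: none
Why: Catalytic enantioselective Mukaiyama aldol, in which two-point binding of the glyoxylate to the chiral scandium–pybox cation exposes one aldehyde face so that C2 is set as 2R under catalyst control, while the open silyl-transfer transition state leaves C5 and both alkenes untouched.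

Step 9
Reactants: 13 (R)-hex-5-en-2-yl (2R,5S)-5-(tert-butyldimethylsilyloxy)-2-hydroxy-4-oxooct-7-enoate
Product: 14 (R)-hex-5-en-2-yl (2R)-3-{2-[(S)-1-(tert-butyldimethylsilyloxy)but-3-enyl]-1,3-dioxolan-2-yl}-2-hydroxypropanoate
Conditions: (Me3SiOCH2)2 (3 equiv), Me3SiOTf (5 mol%), CH2Cl2, −78 to −30 °C; pyridine quench
Reagents that add atoms: 1,2-bis(trimethylsilyloxy)ethane, C[Si](C)(C)OCCO[Si](C)(C)C
Why: Noyori silyl-transfer ketalisation, driven by formation of (Me3Si)2O at low temperature, masks the C4 ketone so that C3–H is no longer acidic and elimination to the enone becomes impossible in the later substitution.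

Step 10
Reactants: 14 (R)-hex-5-en-2-yl (2R)-3-{2-[(S)-1-(tert-butyldimethylsilyloxy)but-3-enyl]-1,3-dioxolan-2-yl}-2-hydroxypropanoate
Product: 15 (2R,5S,11R)-5-(tert-butyldimethylsilyloxy)-4,4-(ethylenedioxy)-2-hydroxydodec-7-en-11-olide (E/Z mixture)
Conditions: second-generation Grubbs catalyst RuCl2(=CHPh)(PCy3)(H2IMes) (5 mol%), CH2Cl2 (2 mM), 40 °C
Reagents that add atoms: none
Why: Ring-closing metathesis of two unhindered terminal alkenes at high dilution closes the 12-membered lactone at C7=C8 with loss of ethylene, and the alkene geometry is irrelevant because it is reduced next.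

Step 11
Reactants: 15 (2R,5S,11R)-5-(tert-butyldimethylsilyloxy)-4,4-(ethylenedioxy)-2-hydroxydodec-7-en-11-olide
Product: 16 (2R,5S,11R)-5-(tert-butyldimethylsilyloxy)-4,4-(ethylenedioxy)-2-hydroxydodecan-11-olide
Conditions: H2 (1 atm), Pd on carbon (10% Pd/C), EtOAc, rt
Reagents that add atoms: none
Why: Heterogeneous catalytic hydrogenation saturates C7=C8 before any sulfur is present, and the silyl ether, ketal, lactone and free carbinol are inert.

Step 12
Reactants: 16 (2R,5S,11R)-5-(tert-butyldimethylsilyloxy)-4,4-(ethylenedioxy)-2-hydroxydodecan-11-olide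
Product: 17 (2R,5S,11R)-5-(tert-butyldimethylsilyloxy)-4,4-(ethylenedioxy)-2-(trifluoromethylsulfonyloxy)dodecan-11-olide
Conditions: Tf2O, 2,6-lutidine, CH2Cl2, −78 °C; used directly after cold work-up
Reagents that add atoms: trifluoromethanesulfonic anhydride, O=S(=O)(OS(=O)(=O)C(F)(F)F)C(F)(F)F
Why: O-sulfonylation with a hindered non-nucleophilic base occurs at oxygen with retention at C2 and gives an α-triflyloxy lactone that is highly reactive in SN2.

Step 13
Reactants: 17 (2R,5S,11R)-5-(tert-butyldimethylsilyloxy)-4,4-(ethylenedioxy)-2-(trifluoromethylsulfonyloxy)dodecan-11-olide (2.00 equiv)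
Product: 19 bis[(2S,5S,11R)-5-(tert-butyldimethylsilyloxy)-4,4-(ethylenedioxy)dodecan-11-olid-2-yl] sulfide, via macrolide sodium thiolate 18 (not isolated)
Conditions: Na2S (anhydrous, 0.50 equiv), DMF, −40 to 0 °C, argon
Reagents that add atoms: sodium sulfide, [Na+].[Na+].[S-2]
Why: Double SN2 thioetherification, in which sulfide and then the thiolate 18 each displace one α-triflate with clean inversion (2R to 2S at both centres), and the C4 ketal removes the E1cB pathway so no planar enone can scramble C2.

Step 14
Reactants: 19 bis[(2S,5S,11R)-5-(tert-butyldimethylsilyloxy)-4,4-(ethylenedioxy)dodecan-11-olid-2-yl] sulfide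
Product: 20 thiocladospolide F, bis[(2S,5S,11R)-5-hydroxy-4-oxododecan-11-olid-2-yl] sulfide
Conditions: 2 M aq. HCl/THF (1:2), rt to 40 °C
Reagents that add atoms: water, O
Why: Acid hydrolysis cleaves both dioxolanes and both silyl ethers in one operation, and acid is chosen because the β-keto sulfide and the lactones tolerate it whereas base would trigger retro-thia-Michael cleavage.

**Compound list**

1 | L-allylglycine, (S)-2-aminopent-4-enoic acid | N[C@@H](CC=C)C(=O)O | starting material
2 | (S)-2-hydroxypent-4-enoic acid | O[C@@H](CC=C)C(=O)O | intermediate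
3 | (S)-2-hydroxy-N-methoxy-N-methylpent-4-enamide | O[C@@H](CC=C)C(=O)N(C)OC | intermediate
4 | (S)-2-(tert-butyldimethylsilyloxy)-N-methoxy-N-methylpent-4-enamide | CC(C)(C)[Si](C)(C)O[C@@H](CC=C)C(=O)N(C)OC | intermediate
5 | (S)-3-(tert-butyldimethylsilyloxy)hex-5-en-2-one | CC(C)(C)[Si](C)(C)O[C@@H](CC=C)C(C)=O | intermediate
6 | lithium (S)-3-(tert-butyldimethylsilyloxy)hexa-1,5-dien-2-olate (not isolated) | CC(C)(C)[Si](C)(C)O[C@@H](CC=C)C(=C)[O-].[Li+] | intermediate
7 | (S)-3-(tert-butyldimethylsilyloxy)-2-(trimethylsilyloxy)hexa-1,5-diene | CC(C)(C)[Si](C)(C)O[C@@H](CC=C)C(=C)O[Si](C)(C)C | intermediate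
8 | (R)-hex-5-en-2-ol | C[C@@H](O)CCC=C | starting material
9 | L-(+)-tartaric acid, (2R,3R) | OC(=O)[C@H](O)[C@@H](O)C(=O)O | starting material
10 | bis[(R)-hex-5-en-2-yl] (2R,3R)-tartrate | C=CCC[C@@H](C)OC(=O)[C@H](O)[C@@H](O)C(=O)O[C@H](C)CCC=C | intermediate
11 | (R)-hex-5-en-2-yl glyoxylate | C[C@@H](OC(=O)C=O)CCC=C | intermediate
12 | (R)-hex-5-en-2-yl (2R,5S)-5-(tert-butyldimethylsilyloxy)-4-oxo-2-(trimethylsilyloxy)oct-7-enoate (not isolated) | C=CCC[C@@H](C)OC(=O)[C@H](O[Si](C)(C)C)CC(=O)[C@H](CC=C)O[Si](C)(C)C(C)(C)C | intermediate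
13 | (R)-hex-5-en-2-yl (2R,5S)-5-(tert-butyldimethylsilyloxy)-2-hydroxy-4-oxooct-7-enoate | C=CCC[C@@H](C)OC(=O)[C@H](O)CC(=O)[C@H](CC=C)O[Si](C)(C)C(C)(C)C | intermediate
14 | (R)-hex-5-en-2-yl (2R)-3-{2-[(S)-1-(tert-butyldimethylsilyloxy)but-3-enyl]-1,3-dioxolan-2-yl}-2-hydroxypropanoate | C=CCC[C@@H](C)OC(=O)[C@H](O)CC1(OCCO1)[C@H](CC=C)O[Si](C)(C)C(C)(C)C | intermediate
15 | (2R,5S,11R)-5-(tert-butyldimethylsilyloxy)-4,4-(ethylenedioxy)-2-hydroxydodec-7-en-11-olide (E/Z mixture at C7=C8) | C[C@@H]1CCC=CC[C@H](O[Si](C)(C)C(C)(C)C)C2(OCCO2)C[C@@H](O)C(=O)O1 | intermediate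
16 | (2R,5S,11R)-5-(tert-butyldimethylsilyloxy)-4,4-(ethylenedioxy)-2-hydroxydodecan-11-olide | C[C@@H]1CCCCC[C@H](O[Si](C)(C)C(C)(C)C)C2(OCCO2)C[C@@H](O)C(=O)O1 | intermediate
17 | (2R,5S,11R)-5-(tert-butyldimethylsilyloxy)-4,4-(ethylenedioxy)-2-(trifluoromethylsulfonyloxy)dodecan-11-olide | C[C@@H]1CCCCC[C@H](O[Si](C)(C)C(C)(C)C)C2(OCCO2)C[C@@H](OS(=O)(=O)C(F)(F)F)C(=O)O1 | intermediate
18 | sodium (2S,5S,11R)-5-(tert-butyldimethylsilyloxy)-4,4-(ethylenedioxy)dodecan-11-olide-2-thiolate (not isolated) | C[C@@H]1CCCCC[C@H](O[Si](C)(C)C(C)(C)C)C2(OCCO2)C[C@H]([S-])C(=O)O1.[Na+] | intermediate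
19 | bis[(2S,5S,11R)-5-(tert-butyldimethylsilyloxy)-4,4-(ethylenedioxy)dodecan-11-olid-2-yl] sulfide | C[C@@H]1CCCCC[C@H](O[Si](C)(C)C(C)(C)C)C2(OCCO2)C[C@H](S[C@H]3CC4(OCCO4)[C@@H](O[Si](C)(C)C(C)(C)C)CCCCC[C@@H](C)OC3=O)C(=O)O1 | intermediate
20 | thiocladospolide F, bis[(2S,5S,11R)-5-hydroxy-4-oxododecan-11-olid-2-yl] sulfide | C[C@@H]1CCCCC[C@H](O)C(=O)C[C@H](S[C@H]2CC(=O)[C@@H](O)CCCCC[C@@H](C)OC2=O)C(=O)O1 | target

**Step count**

Total step count: 14.
Longest linear sequence: 12 steps (steps 1 to 5, then 8 to 14, from L-allylglycine); steps 6 and 7 are the two-step glyoxylate branch.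

**Three steps most likely to fail, each with a fallback**

Step 13 (double SN2 with Na2S). The dianionic sulfide is basic as well as nucleophilic, so E2 loss of triflate, epimerisation of the α-triflyloxy lactone or a stalled mono-substitution could erode the yield. The fallback sets out from compound 17 and comes back at compound 19, and it replaces the one-pot sulfide dianion by a monofunctional sulfur nucleophile followed by a thiol–triflate coupling. One half of 17 is treated with KSC(O)CH3 in DMF at −20 °C, which gives, with inversion, (2S,5S,11R)-2-(acetylthio)-5-(tert-butyldimethylsilyloxy)-4,4-(ethylenedioxy)dodecan-11-olide F1. Pyrrolidine in degassed CH2Cl2 at 0 °C removes the acetyl group and gives (2S,5S,11R)-5-(tert-butyldimethylsilyloxy)-4,4-(ethylenedioxy)-2-mercaptododecan-11-olide F2. The thiol is then combined with the second half of 17 and iPr2NEt in DMF at −20 °C, and this second inversion delivers 19.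

Step 9 (ketalisation of the acyclic aldol). The ketone is flanked by a silyloxy methine, and under Me3SiOTf the oxocarbenium ion could be intercepted by the pendant allyl group (Prins-type closure) or the free aldol unit could cleave. The fallback sets out from compound 13 and comes back at compound 16, and it changes the order so that the ring is closed and the alkenes are removed before the carbonyl is masked. Ring-closing metathesis of 13 with the same ruthenium catalyst gives (2R,5S,11R)-5-(tert-butyldimethylsilyloxy)-2-hydroxy-4-oxododec-7-en-11-olide F3 as an E/Z mixture. Hydrogenation over Pd on carbon gives (2R,5S,11R)-5-(tert-butyldimethylsilyloxy)-2-hydroxy-4-oxododecan-11-olide F4. The silyl-transfer ketalisation with (Me3SiOCH2)2 and catalytic Me3SiOTf is then run on this alkene-free, conformationally restrained ring ketone to give 16.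

Step 14 (global unmasking). The dioxolane next to an oxygenated carbon may need acid strong enough to threaten the lactones or to cause acid-promoted loss of the sulfide. The fallback sets out from compound 19 and comes back at compound 20, and it separates silyl cleavage from ketone release and replaces hydrolysis by acetal exchange. HF·pyridine in THF/pyridine at 0 °C to rt removes both silyl ethers and gives bis[(2S,5S,11R)-4,4-(ethylenedioxy)-5-hydroxydodecan-11-olid-2-yl] sulfide F5. The dioxolanes are then exchanged into the solvent with catalytic TsOH·H2O in dry acetone at rt, which releases both ketones without water and gives 20.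

**Further compounds**

F1 | step 13 | (2S,5S,11R)-2-(acetylthio)-5-(tert-butyldimethylsilyloxy)-4,4-(ethylenedioxy)dodecan-11-olide | C[C@@H]1CCCCC[C@H](O[Si](C)(C)C(C)(C)C)C2(OCCO2)C[C@H](SC(C)=O)C(=O)O1
F2 | step 13 | (2S,5S,11R)-5-(tert-butyldimethylsilyloxy)-4,4-(ethylenedioxy)-2-mercaptododecan-11-olide | C[C@@H]1CCCCC[C@H](O[Si](C)(C)C(C)(C)C)C2(OCCO2)C[C@H](S)C(=O)O1
F3 | step 9 | (2R,5S,11R)-5-(tert-butyldimethylsilyloxy)-2-hydroxy-4-oxododec-7-en-11-olide (E/Z mixture) | C[C@@H]1CCC=CC[C@H](O[Si](C)(C)C(C)(C)C)C(=O)C[C@@H](O)C(=O)O1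
F4 | step 9 | (2R,5S,11R)-5-(tert-butyldimethylsilyloxy)-2-hydroxy-4-oxododecan-11-olide | C[C@@H]1CCCCC[C@H](O[Si](C)(C)C(C)(C)C)C(=O)C[C@@H](O)C(=O)O1
F5 | step 14 | bis[(2S,5S,11R)-4,4-(ethylenedioxy)-5-hydroxydodecan-11-olid-2-yl] sulfide | C[C@@H]1CCCCC[C@H](O)C2(OCCO2)C[C@H](S[C@H]3CC4(OCCO4)[C@@H](O)CCCCC[C@@H](C)OC3=O)C(=O)O1
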